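The C2 bromine and the C3 dimethylaminomethyl group on the pyrrole ring are traced back to a 3-(dimethylaminomethylene)oxindole: its lactam C=O becomes C2–Br and its exocyclic enamine carbon becomes the side-chain CH2. Cutting that oxindole at the C3–C3a bond leaves an N-methyl anilide carrying a β-dimethylamino acrylamide, with iodine ortho to nitrogen and bromines at the future C5 and C6. One intramolecular Heck reaction forms C3–C3a and closes the five-membered lactam with every skeletal atom, the side-chain nitrogen included, already in place. Exchange of the lactam oxygen for bromine with aromatization, then iminium reduction, completes the target.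

Key step: step 5

Remark: iminium salt 10 is drawn as its bromide (the counter-ion in the flask may equally be dibromophosphate), and 9 is drawn as the Z isomer expected from syn insertion and syn elimination; either alkene geometry leads to the same ion 10.

Step 1
Reactants: 1 3,4-dibromoaniline
Product: 2 4,5-dibromo-2-iodoaniline
Conditions: N-iodosuccinimide (1.05 equiv), AcOH, rt, dark
Reagents that add atoms: N-iodosuccinimide, O=C1CCC(=O)N1I
Why: Electrophilic aromatic iodination directed by the amino group, whose para position is blocked by bromine and whose ortho position between NH2 and Br is crowded, so iodine should enter at the free ortho carbon C6.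

Step 2
Reactants: 2 4,5-dibromo-2-iodoaniline
Product: 4 4,5-dibromo-2-iodo-N-methylaniline, via N-methoxymethyl aniline 3 (not isolated)
Conditions: (CH2O)n, NaOMe, MeOH, rt → 50 °C; then NaBH4, reflux
Reagents that add atoms: paraformaldehyde, as formaldehyde C=O (the N-methyl carbon); methanol, CO (methoxy group of intermediate 3 only)
Why: Reductive N-methylation in which the primary aniline condenses with formaldehyde in basic methanol to the hemiaminal ether and borohydride replaces methoxide by hydride, a sequence that should stop at the mono-methyl stage and leave the aryl halides untouched.

Step 3
Reactants: 4 4,5-dibromo-2-iodo-N-methylaniline; 5 propiolic acid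
Product: 6 N-(4,5-dibromo-2-iodophenyl)-N-methylprop-2-ynamide
Conditions: DCC, CH2Cl2, 0 °C → rt (no DMAP)
Reagents that add atoms: none
Why: Carbodiimide-mediated amide coupling in which DCC activates the acid in situ for N-acylation of the secondary aniline, run without a nucleophilic catalyst so that nothing adds to the alkyne β-carbon.

Step 4
Reactants: 6 N-(4,5-dibromo-2-iodophenyl)-N-methylprop-2-ynamide; 7 dimethylamine
Product: 8 (E)-N-(4,5-dibromo-2-iodophenyl)-3-(dimethylamino)-N-methylprop-2-enamide
Conditions: Me2NH (2 M in THF, excess), THF, 0 °C → rt
Reagents that add atoms: none
Why: Aza-Michael addition of a secondary amine to the electron-poor alkyne, which should give the thermodynamically preferred E push–pull enaminone (NMe2 trans to the carbonyl).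

Step 5
Reactants: 8 (E)-N-(4,5-dibromo-2-iodophenyl)-3-(dimethylamino)-N-methylprop-2-enamide
Product: 9 (Z)-5,6-dibromo-3-[(dimethylamino)methylidene]-1-methylindolin-2-one
Conditions: Pd(OAc)2 (5 mol %), Bu4NCl, NaOAc, degassed DMF, 70 °C
Reagents that add atoms: none
Why: Zerovalent palladium formed in situ from Pd(OAc)2 inserts into the aryl C–I bond, the arylpalladium species adds syn across the push–pull alkene with the aryl carbon bonding to the amide α-carbon, and after rotation about the new exocyclic bond syn β-hydride elimination of the C3 hydrogen restores the conjugated enaminone while NaOAc regenerates the catalyst. The closest known reaction type is the intramolecular Heck cyclization of N-alkyl-N-(2-haloaryl)acrylamides to 3-alkylideneoxindoles, and the related palladium-catalysed C-arylation of N-(2-haloaryl) enaminones would form the same bond because the α-carbon is also the nucleophilic carbon of the enaminone. The five-membered lactam, the later pyrrole ring, closes in the 5-exo-trig mode and forms C3–C3a. No stereocentre is created, the syn insertion and syn elimination should deliver the Z alkene, and the geometry is immaterial because this double bond becomes the iminium of 10. The step needs C–I over C–Br selectivity, secured by the much faster oxidative addition of the iodide under phosphine-free conditions at moderate temperature, and 5-exo over 6-endo closure, secured by the short N-methyl amide tether whose preferred rotamer holds the aryl ring cis to the acyl chain so that only the α-carbon reaches palladium.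

Step 6
Reactants: 9 (Z)-5,6-dibromo-3-[(dimethylamino)methylidene]-1-methylindolin-2-one
Product: 11 2,5,6-tribromo-1-methylgramine, via iminium bromide 10 (not isolated)
Conditions: POBr3 (1.3 equiv), ClCH2CH2Cl, 0 → 60 °C; then THF, NaBH4 (excess), MeOH added dropwise, −20 → 0 °C; aq. NaHCO3
Reagents that add atoms: phosphorus oxybromide, O=P(Br)(Br)Br
Why: Vilsmeier-type activation in which POBr3 turns the lactam oxygen into a phosphate leaving group that bromide replaces at C2 with aromatization to the 2-bromoindol-3-ylmethyleneiminium ion (the intermediate of the haloformylation of oxindoles), followed by borohydride reduction of the exocyclic iminium carbon to the tertiary amine without touching the C–Br bonds.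

Compound list
1 | 3,4-dibromoaniline | Nc1ccc(Br)c(Br)c1 | starting material
2 | 4,5-dibromo-2-iodoaniline | Nc1cc(Br)c(Br)cc1I | intermediate
3 | 4,5-dibromo-2-iodo-N-(methoxymethyl)aniline | COCNc1cc(Br)c(Br)cc1I | intermediate
4 | 4,5-dibromo-2-iodo-N-methylaniline | CNc1cc(Br)c(Br)cc1I | intermediate
5 | propiolic acid (prop-2-ynoic acid) | C#CC(=O)O | starting material
6 | N-(4,5-dibromo-2-iodophenyl)-N-methylprop-2-ynamide | C#CC(=O)N(C)c1cc(Br)c(Br)cc1I | intermediate
7 | dimethylamine | CNC | starting material
8 | (E)-N-(4,5-dibromo-2-iodophenyl)-3-(dimethylamino)-N-methylprop-2-enamide | CN(C)/C=C/C(=O)N(C)c1cc(Br)c(Br)cc1I | intermediate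
9 | (Z)-5,6-dibromo-3-[(dimethylamino)methylidene]-1-methylindolin-2-one | CN(C)/C=C1\C(=O)N(C)c2cc(Br)c(Br)cc21 | intermediate
10 | N-[(2,5,6-tribromo-1-methylindol-3-yl)methylidene]-N-methylmethanaminium bromide | C[N+](C)=Cc1c(Br)n(C)c2cc(Br)c(Br)cc12.[Br-] | intermediate
11 | 2,5,6-tribromo-1-methylgramine, 1-(2,5,6-tribromo-1-methylindol-3-yl)-N,N-dimethylmethanamine | CN(C)Cc1c(Br)n(C)c2cc(Br)c(Br)cc12 | target

Total step count: 6
Longest linear sequence: 6 steps (1 → 2 → 4 → 6 → 8 → 9 → 11)

Steps most likely to fail

Step 5 carries the main risk. Palladium may also insert into the C–Br bonds as the iodide is consumed, leading to oligomers. The arylpalladium species may instead be reduced (loss of iodine without ring closure), or the catalyst may precipitate before closure. The fallback sets out from 8 and closes the ring with a radical instead of palladium. Bu3SnH (slow addition) and AIBN in toluene at 80 °C should abstract iodine selectively. The aryl radical should close 5-exo onto the amide α-carbon, and the resulting α-amino radical should be reduced to 5,6-dibromo-3-[(dimethylamino)methyl]-1-methylindolin-2-one F1 (racemic at C3, a centre that vanishes on aromatization). F1, handled without delay because a β-amino lactam can lose dimethylamine, would be heated with POBr3 in ClCH2CH2Cl, the known conversion of 3-substituted oxindoles into 2-bromoindoles. This should give 11 directly, so the detour comes back to the route at 11 and bypasses 9 and 10.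

Step 6 is next. In the one-pot sequence hydride may attack C2 and expel bromide, the iminium ion may collapse by adventitious hydrolysis before reduction, or borane formed from acid and borohydride may bind the product amine. The fallback sets out from 9: POBr3 is used as in the route to reach 10, which is then deliberately hydrolysed with aqueous NaOAc to 2,5,6-tribromo-1-methylindole-3-carbaldehyde F2, a stable and purifiable aldehyde. Reductive amination of F2 with dimethylamine 7 (Ti(OiPr)4, then NaBH4 in EtOH) should return to the route at 11.

Step 3 is the third. N-Acylation of the hindered, weakly nucleophilic secondary aniline may be slow, so that the activated propiolic acid rearranges to the N-acylurea or oligomerizes before it is captured. The fallback sets out from 4 and avoids the alkynamide. Acylation with commercially available (E)-3-ethoxyacryloyl chloride (pyridine, CH2Cl2, 0 °C → rt) should give (E)-N-(4,5-dibromo-2-iodophenyl)-3-ethoxy-N-methylprop-2-enamide F3. Heating F3 with excess dimethylamine 7 in EtOH in a sealed tube should exchange the ethoxy group for the amine by conjugate addition–elimination. This comes back to the route at 8 and bypasses 6.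

Further compounds
F1 | step 5 | 5,6-dibromo-3-[(dimethylamino)methyl]-1-methylindolin-2-one (racemic) | CN(C)CC1C(=O)N(C)c2cc(Br)c(Br)cc21
F2 | step 6 | 2,5,6-tribromo-1-methylindole-3-carbaldehyde | O=Cc1c(Br)n(C)c2cc(Br)c(Br)cc12
F3 | step 3 | (E)-N-(4,5-dibromo-2-iodophenyl)-3-ethoxy-N-methylprop-2-enamide | CCO/C=C/C(=O)N(C)c1cc(Br)c(Br)cc1I
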